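(All runs are simulated from invented constants, noise included.)

In a one-step world target rises from the first minute, in proportion to catalyst. The ash and cedar runs did not: at 6.00 min both read 0%, and only then did they climb.

common to all: gas 200 mM (held); catalyst 6.4 mol%

| charge | substrate | remark | time |
|---|---|---|---|
| ash | 1.1 M | run made earlier |  |
| cedar | 1.8 M | run made earlier |  |
| flask | 0.80 M |  | 50 min |

| run | time / min | target / % |
|---|---|---|
| ash | 6.00 | 0 |
| ash | 12.0 | 0.6 |
| ash | 20.0 | 1.7 |
| ash | 25.0 | 2.8 |
| ash | 30.0 | 3.9 |
| cedar | 6.00 | 0 |
| cedar | 12.0 | 1.3 |
| cedar | 20.0 | 4.2 |
| cedar | 25.0 | 6.0 |
| cedar | 30.0 | 7.3 |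

(standard deviation of a reading: 0.3 percentage points)

- at the start none of the gas is in solution

- blue: doubling the transfer coefficient of the gas, all else as stated
- teal: doubling the amount of catalyst, all else as stated
- amber: doubling the saturation concentration of gas, all else as stated

- target at 50 min, in percent of the substrate charged
- the change that raises the amount of target at 50 min, in percent of the substrate charged most ("none" if none brings more than 2 percentage points) (blue / teal / amber / none)
- amount of target at 50 min, in percent of the substrate charged, after amber

A lag set by gas entering solution keeps its real minutes. A lag set by a catalysed step that must fill first shrinks as catalyst grows. So I multiplied elapsed time by the catalyst concentration and divided by that of ash. On this catalyst clock 36.4 min is where the flask stands at 50 min (Selwyn's test). Cedar at 20.0 min stood at 32.7 min and read 4.2%, while ash at 30.0 min read 3.9%. The two runs lay close to one curve.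

I ran the flask along that curve. In the first instants no gas is in solution, and the curve stays flat. In the middle it steepens, as if something forms first and then passes on. At the end the flask lies between cedar's 32.7 min and 40.9 min, and interpolation gave me 5.00%.

Teal doubles the clock, past the readings, so I extrapolated. From ash at 25.0 min to cedar at 30.0 min the clock rose by a factor of 1.96 and target by 2.61. That gave teal 13.0%, a gain of 8 percentage points. Amber, with gas at first order, gave 10.0%. Blue does not move the clock. Teal's gain was larger than amber's, so I chose teal.

The forecast gave 5.4%, amber and 10.5%, holding that “Amber should about double the rate if the reaction is first order in gas”. My figure for the flask stood lower, and my choice differed.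

The flask gave 5.53%, and 10.1% after amber. Gains were 9.3 points for teal, 4.6 points for amber and 0.16 points for blue, so teal raised target most.

    substrate + catalyst ⇌ catalyst + intermediate (K = 1.00, k = 0.00351 /M/s)
    reagent + catalyst + intermediate → catalyst + target (k = 0.0108 /M²/s)
    gas ⇌ reagent, rate k3*(csat - [reagent]) (kL = 0.00317 /s)

Doubling the clock multiplied the flask's target by 2.68, beside my 2.61 from the readings. The neighbouring flask, charged with 26 mol% catalyst, stood at 148 min on the clock, 4.07 times the flask's, or about two doublings. That factor squared gave 39.7%. The neighbouring flask gave 31.9%, less than that. At 50.0 min the neighbouring flask held 38.7% substrate and 29.4% intermediate, against 66.2% substrate in the flask.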